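You may stop anywhere up to 50 h, so the time of reading is yours to choose, and you want the moment intermediate A peaks.

| flask | starting material | solid reagent | remark | time |
|---|---|---|---|---|
| gamma | 1 M | 1.7 M | run made earlier |  |
| flask | 1.0 M | 1.10 M |  | 50 h |

gamma run (percent of the starting material charged)

| time / h | intermediate A / % | target / % | starting material / % |
|---|---|---|---|
| 1.33 | 42.2 | 0.7 | 33.8 |
| 3.00 | 30.4 | 0.5 | 7.6 |
| 4.00 | 21.6 | 1.1 | 3.2 |
| 6.00 | 8.1 | 0.7 | 0 |
| 8.00 | 4.3 | 0.5 | 0.2 |
| 10.0 | 0.8 | 0.3 | 0 |

(standard deviation of a reading: 0.5 percentage points)

- solid, in amounts per volume of the solution: solid reagent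
- at the start none of the solid reagent is in solution

- the moment within 50 h at which there is most intermediate A
- the amount of intermediate A, in percent of the starting material charged, at that time

The bench habit is to take the highest reading of the earlier run as the peak: in the gamma run, 42.2% at 1.33 h. The habit gives out on the time axis, since the next reading comes 2.26 times later and the peak may lie on either side of the one you picked.

So integrate instead, my own reckoning. Suppose starting material and intermediate A each fall with a fixed rate constant (pseudo-first-order). In the gamma run, starting material is down to 7.6% at 3.00 h. For intermediate A you take the two later readings in the second line below, where hardly any starting material is left to feed it: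

k(start) = ln(whole charge / part left) / time = 0.859 h⁻¹

k(A) = ln(21.6% / 8.1%) / (6.00 h − 4.00 h) = 0.490 h⁻¹

t(peak) = ln(k(start) / k(A)) / (k(start) − k(A)) = 1.52 h

This is the peak time, the moment when inflow into intermediate A equals its outflow. Scaling the curve through the reading at 1.33 h gives a height of 42.6%. I assume the flask's solid charge, 0.647 of the gamma one, changes neither constant.

The forecast gives 1.5 h (1.1 h to 2.2 h) and 44% (39% to 48%), expecting that “dissolved reagent stays constant, held at saturation by excess solid”. Its height stands above mine.

The flask peaks at 1.47 h with 42.9%, inside both forecast ranges and beside the reckoned 1.52 h.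

    solid reagent ⇌ partner, rate k1*(cs1 - [partner]) while solid is left; crystals form when [partner] > cs1 (solubility = 0.0900 M, k = 5.20 × 10⁻⁴ s⁻¹)
    intermediate A → intermediate B (k = 1.50 × 10⁻⁴ s⁻¹)
    partner + intermediate D ⇌ target (K = 0.210 M⁻¹, k = 9.40 × 10⁻⁵ M⁻¹ s⁻¹)
    starting material + partner → intermediate C (k = 2.50 × 10⁻⁴ M⁻¹ s⁻¹)
    intermediate B ⇌ intermediate D (K = 0.770, k = 2.90 × 10⁻⁴ s⁻¹)
    partner + intermediate C ⇌ intermediate E (K = 3.00 M⁻¹, k = 0.00330 M⁻¹ s⁻¹)
    starting material → intermediate A (k = 2.20 × 10⁻⁴ s⁻¹)

In the flask at 0.815 h, partner is made 1.85 times faster than it is used up, each step taken net. At the best time c(partner) is 0.0704 M, and solid reagent stands at 90.1% of its own charge.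

A neighbouring flask with the same charges is read at 30 h, which is 19.7 times the peak time, so the peak lies inside its window and the reckoning gives 42.6%. Computed, its highest amount of intermediate A is 42.9%.

The earlier runs and the new flask stem from a simulated flask from invented constants; scatter was added.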